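The lower pyran ring (O1–C2–C3–C4–C4a–C8a), and incidentally the upper one, is first made one atom smaller. The disconnection is C4–C4a: in a 3-methylidene-2,3-dihydrobenzofuran the exocyclic CH2 is the future C4. An iodine(III)-induced 1,2-shift of the electron-rich phloroglucinol carbon C4a from C3 to this CH2 enlarges the furan ring to the chroman-3-one in one operation. It exploits the C3 oxygen flanked by a benzylic C4 methylene on the trioxygenated A ring, and leaves C2 (set by Ir-catalysed allylic etherification) untouched. Reduction gives benzylated epigallocatechin, which serves as C8-bromo 3-O-gallate nucleophile and as 4-alkoxy electrophile for the 4β→6 coupling.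

Key step: step 7

Remark: 1, 5 and 14 are taken as purchased; "Ar" in names stands for 3,4,5-tris(benzyloxy)phenyl.
Assumption: the (Sa,Sc,Sc)-phosphoramidite is taken to give the (S)-ether in step 5; should the sense of induction be the opposite, its enantiomer is used.

Step 1
Reactants: 1 3,4,5-tris(benzyloxy)benzaldehyde
Product: 2 ethyl (2E)-3-Ar-prop-2-enoate
Conditions: Ph3P=CHCO2Et, toluene, 90 °C
Reagents that add atoms: (carbethoxymethylene)triphenylphosphorane, CCOC(=O)C=P(c1ccccc1)(c1ccccc1)c1ccccc1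
Why: Wittig olefination with a stabilised ylide should give the (E)-enoate.

Step 2
Reactants: 2 ethyl (2E)-3-Ar-prop-2-enoate
Product: 3 (2E)-3-Ar-prop-2-en-1-ol
Conditions: DIBAL-H (2.3 equiv), CH2Cl2, −78 °C; Rochelle salt
Reagents that add atoms: none
Why: DIBAL-H 1,2-reduction of the enoate should give the allylic alcohol without touching the alkene.

Step 3
Reactants: 3 (2E)-3-Ar-prop-2-en-1-ol
Product: 4 methyl (2E)-3-Ar-prop-2-en-1-yl carbonate
Conditions: ClCO2Me, pyridine, CH2Cl2, 0 °C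
Reagents that add atoms: methyl chloroformate, COC(=O)Cl
Why: Acylation of the primary alcohol should give the linear allylic carbonate needed as π-allyl precursor.

Step 4
Reactants: 5 3,5-bis(benzyloxy)phenol
Product: 6 3,5-bis(benzyloxy)-2-iodophenol
Conditions: NIS (1.0 equiv), CH2Cl2, −20 → 0 °C
Reagents that add atoms: N-iodosuccinimide, O=C1CCC(=O)N1I
Why: Electrophilic aromatic iodination should take place ortho to the free hydroxyl (the two ortho positions are equivalent), and any 4-iodo isomer is removed by chromatography.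

Step 5
Reactants: 6 3,5-bis(benzyloxy)-2-iodophenol; 4 methyl (2E)-3-Ar-prop-2-en-1-yl carbonate
Product: 8 1,5-bis(benzyloxy)-2-iodo-3-{[(1S)-1-Ar-prop-2-en-1-yl]oxy}benzene, via lithium phenoxide 7 (not isolated)
Conditions: LiHMDS, THF, 0 °C; then 4, [Ir(cod)Cl]2 (2 mol %), (Sa,Sc,Sc)-binaphthyl bis(1-phenylethyl)phosphoramidite (4 mol %, pre-activated with n-PrNH2), THF, 40 °C
Reagents that add atoms: none
Why: Ir-catalysed asymmetric allylic etherification of a linear cinnamyl carbonate with an aryloxide should give the branched ether, the C–O stereocentre (future C2) being set by the cyclometalated phosphoramidite catalyst.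

Step 6
Reactants: 8 1,5-bis(benzyloxy)-2-iodo-3-{[(1S)-1-Ar-prop-2-en-1-yl]oxy}benzene
Product: 9 (2R)-4,6-bis(benzyloxy)-3-methylidene-2-Ar-2,3-dihydro-1-benzofuran
Conditions: Pd(OAc)2 (10 mol %), PPh3 (25 mol %), Ag2CO3 (1.5 equiv), MeCN, 70 °C
Reagents that add atoms: none
Why: Intramolecular 5-exo-trig Heck reaction followed by β-hydride elimination of the only available C3 hydrogen should give the exocyclic alkene, silver carbonate suppressing Pd–H re-addition; the stereocentre is not touched.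

Step 7
Reactants: 9 (2R)-4,6-bis(benzyloxy)-3-methylidene-2-Ar-2,3-dihydro-1-benzofuran
Product: 11 (2R)-5,7-bis(benzyloxy)-2-Ar-2H-chromen-3(4H)-one, via iodonium adduct 10 (not isolated)
Conditions: PhI(OH)OTs (1.1 equiv), MeCN–H2O 9:1, −10 → 0 °C; crude ketone taken on at once
Reagents that add atoms: water, O
Why: The iodine(III) electrophile adds to the terminal CH2 of the electron-rich exocyclic alkene, water captures the tertiary benzylic cation at C3, and the 2,4,6-trioxygenated aryl carbon (future C4a) then migrates from C3 to the CH2 carbon as iodobenzene departs, the C3 hydroxyl collapsing to the ketone. The closest known reaction is the hydroxy(tosyloxy)iodobenzene-mediated ring expansion of 1-methylidene benzocycloalkanes to the homologous ketones, a Tiffeneau–Demjanov-type semipinacol shift. No ring is closed: the five-membered O1–C2–C3–C3a–C7a ring is enlarged to the six-membered O1–C2–C3–C4–C4a–C8a ring by insertion of the former exocyclic carbon as C4 (C4–C4a formed, C3–C4a cleaved). No stereocentre is created, the C2 stereocentre is not involved and C3 becomes trigonal. The step needs aryl rather than C2 migration, which the high migratory aptitude of the phloroglucinol ring against the oxygen-bearing C2 should secure. It also needs the alkene to react before the arenes and before loss of the C2 proton, for which low temperature, the aqueous medium and only a slight excess of reagent are chosen.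

Step 8
Reactants: 11 (2R)-5,7-bis(benzyloxy)-2-Ar-2H-chromen-3(4H)-one
Product: 12 (2R,3R)-5,7-bis(benzyloxy)-2-Ar-3,4-dihydro-2H-chromen-3-ol (penta-O-benzyl-(−)-epigallocatechin)
Conditions: L-Selectride (1.5 equiv), LiBr, THF, −78 °C; H2O
Reagents that add atoms: none
Why: The bulky hydride should attack the ketone from the face opposite to the C2 aryl group and give the 2,3-cis alcohol (C3 R) under substrate control, as is known for benzylated flavan-3-ones.

Step 9
Reactants: 12 penta-O-benzyl-(−)-epigallocatechin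
Product: 13 (2R,3R)-5,7-bis(benzyloxy)-8-bromo-2-Ar-3,4-dihydro-2H-chromen-3-ol
Conditions: NBS (1.0 equiv), CH2Cl2, −78 → −40 °C
Reagents that add atoms: N-bromosuccinimide, O=C1CCC(=O)N1Br
Why: Electrophilic bromination of 5,7-dialkoxyflavans is selective for C8, which caps the more nucleophilic A-ring position.

Step 10
Reactants: 13 8-bromo alcohol; 14 3,4,5-tris(benzyloxy)benzoic acid
Product: 15 (2R,3R)-5,7-bis(benzyloxy)-8-bromo-2-Ar-3,4-dihydro-2H-chromen-3-yl 3,4,5-tris(benzyloxy)benzoate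
Conditions: DCC, DMAP (cat.), CH2Cl2, rt
Reagents that add atoms: none
Why: Steglich esterification of the axial C3 hydroxyl should proceed with retention, since no bond to the stereocentre is broken.

Step 11
Reactants: 12 penta-O-benzyl-(−)-epigallocatechin
Product: 16 (2R,3R,4S)-5,7-bis(benzyloxy)-4-(2-ethoxyethoxy)-2-Ar-3,4-dihydro-2H-chromen-3-ol (4β-alkoxy, trans to 3-OH)
Conditions: DDQ (2 equiv), 2-ethoxyethanol (5 equiv), CH2Cl2, rt
Reagents that add atoms: 2-ethoxyethanol, CCOCCO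
Why: DDQ abstracts hydride from the doubly activated benzylic C4 and the alcohol traps the cation trans to the C3 hydroxyl (oxidative benzylic etherification), installing the leaving group for the coupling.

Step 12
Reactants: 16 4β-(2-ethoxyethoxy) alcohol
Product: 17 (2R,3R,4S)-5,7-bis(benzyloxy)-6,8-dibromo-4-(2-ethoxyethoxy)-2-Ar-3,4-dihydro-2H-chromen-3-ol
Conditions: NBS (2.1 equiv), NaHCO3, CH2Cl2, −40 → 0 °C
Reagents that add atoms: N-bromosuccinimide, O=C1CCC(=O)N1Br
Why: Twofold electrophilic bromination blocks C6 and C8 of the electrophile, so that it cannot act as a nucleophile in the coupling.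

Step 13
Reactants: 15 8-bromo gallate (1.5 equiv); 17 dibromo 4-alkoxy electrophile
Product: 19 protected 4β→6 dimer (tridecabenzyl tribromide), via C4 cation 18 (not isolated)
Conditions: TMSOTf (0.3 equiv), CH2Cl2, −78 → −30 °C
Reagents that add atoms: none
Why: Lewis-acid ionisation of the 4-alkoxy group gives the benzylic C4 cation, which the only free A-ring position (C6) of the C8-capped nucleophile should attack anti to the C3 hydroxyl, setting C4 3,4-trans (4β); this is a Friedel–Crafts-type flavan-4-yl arylation with halo-capping.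

Step 14
Reactants: 19 protected 4β→6 dimer
Product: 20 CNP0204196.2, epigallocatechin-(4β→6)-epigallocatechin 3-O-gallate
Conditions: H2 (1 atm), 20% Pd(OH)2/C, Et3N (3.3 equiv), THF–MeOH–H2O, rt; Sephadex LH-20
Reagents that add atoms: none
Why: Hydrogenolysis over Pearlman's catalyst should cleave all thirteen benzyl ethers and the three aryl bromides while the gallate ester and the stereocentres stay untouched.

Compound list
1 | 3,4,5-tris(benzyloxy)benzaldehyde | O=Cc1cc(OCc2ccccc2)c(OCc2ccccc2)c(OCc2ccccc2)c1 | starting material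
2 | ethyl (2E)-3-[3,4,5-tris(benzyloxy)phenyl]prop-2-enoate | CCOC(=O)/C=C/c1cc(OCc2ccccc2)c(OCc2ccccc2)c(OCc2ccccc2)c1 | intermediate
3 | (2E)-3-[3,4,5-tris(benzyloxy)phenyl]prop-2-en-1-ol | OC/C=C/c1cc(OCc2ccccc2)c(OCc2ccccc2)c(OCc2ccccc2)c1 | intermediate
4 | methyl (2E)-3-[3,4,5-tris(benzyloxy)phenyl]prop-2-en-1-yl carbonate | COC(=O)OC/C=C/c1cc(OCc2ccccc2)c(OCc2ccccc2)c(OCc2ccccc2)c1 | intermediate
5 | 3,5-bis(benzyloxy)phenol | Oc1cc(OCc2ccccc2)cc(OCc2ccccc2)c1 | starting material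
6 | 3,5-bis(benzyloxy)-2-iodophenol | Oc1cc(OCc2ccccc2)cc(OCc2ccccc2)c1I | intermediate
7 | lithium 3,5-bis(benzyloxy)-2-iodophenoxide | [Li+].[O-]c1cc(OCc2ccccc2)cc(OCc2ccccc2)c1I | intermediate
8 | 1,5-bis(benzyloxy)-2-iodo-3-{[(1S)-1-[3,4,5-tris(benzyloxy)phenyl]prop-2-en-1-yl]oxy}benzene | C=C[C@H](Oc1cc(OCc2ccccc2)cc(OCc2ccccc2)c1I)c1cc(OCc2ccccc2)c(OCc2ccccc2)c(OCc2ccccc2)c1 | intermediate
9 | (2R)-4,6-bis(benzyloxy)-3-methylidene-2-[3,4,5-tris(benzyloxy)phenyl]-2,3-dihydro-1-benzofuran | C=C1c2c(OCc3ccccc3)cc(OCc3ccccc3)cc2O[C@@H]1c1cc(OCc2ccccc2)c(OCc2ccccc2)c(OCc2ccccc2)c1 | intermediate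
10 | {[(2R)-4,6-bis(benzyloxy)-3-hydroxy-2-[3,4,5-tris(benzyloxy)phenyl]-2,3-dihydro-1-benzofuran-3-yl]methyl}(phenyl)iodonium tosylate (both C3 epimers) | OC1(C[I+]c2ccccc2)c2c(OCc3ccccc3)cc(OCc3ccccc3)cc2O[C@@H]1c1cc(OCc2ccccc2)c(OCc2ccccc2)c(OCc2ccccc2)c1.Cc1ccc(cc1)S(=O)(=O)[O-] | intermediate
11 | (2R)-5,7-bis(benzyloxy)-2-[3,4,5-tris(benzyloxy)phenyl]-2H-chromen-3(4H)-one | O=C1Cc2c(OCc3ccccc3)cc(OCc3ccccc3)cc2O[C@@H]1c1cc(OCc2ccccc2)c(OCc2ccccc2)c(OCc2ccccc2)c1 | intermediate
12 | (2R,3R)-5,7-bis(benzyloxy)-2-[3,4,5-tris(benzyloxy)phenyl]-3,4-dihydro-2H-chromen-3-ol | O[C@@H]1Cc2c(OCc3ccccc3)cc(OCc3ccccc3)cc2O[C@@H]1c1cc(OCc2ccccc2)c(OCc2ccccc2)c(OCc2ccccc2)c1 | intermediate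
13 | (2R,3R)-5,7-bis(benzyloxy)-8-bromo-2-[3,4,5-tris(benzyloxy)phenyl]-3,4-dihydro-2H-chromen-3-ol | O[C@@H]1Cc2c(OCc3ccccc3)cc(OCc3ccccc3)c(Br)c2O[C@@H]1c1cc(OCc2ccccc2)c(OCc2ccccc2)c(OCc2ccccc2)c1 | intermediate
14 | 3,4,5-tris(benzyloxy)benzoic acid | OC(=O)c1cc(OCc2ccccc2)c(OCc2ccccc2)c(OCc2ccccc2)c1 | starting material
15 | (2R,3R)-5,7-bis(benzyloxy)-8-bromo-2-[3,4,5-tris(benzyloxy)phenyl]-3,4-dihydro-2H-chromen-3-yl 3,4,5-tris(benzyloxy)benzoate | O=C(O[C@@H]1Cc2c(OCc3ccccc3)cc(OCc3ccccc3)c(Br)c2O[C@@H]1c1cc(OCc2ccccc2)c(OCc2ccccc2)c(OCc2ccccc2)c1)c1cc(OCc2ccccc2)c(OCc2ccccc2)c(OCc2ccccc2)c1 | intermediate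
16 | (2R,3R,4S)-5,7-bis(benzyloxy)-4-(2-ethoxyethoxy)-2-[3,4,5-tris(benzyloxy)phenyl]-3,4-dihydro-2H-chromen-3-ol | CCOCCO[C@H]1c2c(OCc3ccccc3)cc(OCc3ccccc3)cc2O[C@H](c2cc(OCc3ccccc3)c(OCc3ccccc3)c(OCc3ccccc3)c2)[C@@H]1O | intermediate
17 | (2R,3R,4S)-5,7-bis(benzyloxy)-6,8-dibromo-4-(2-ethoxyethoxy)-2-[3,4,5-tris(benzyloxy)phenyl]-3,4-dihydro-2H-chromen-3-ol | CCOCCO[C@H]1c2c(OCc3ccccc3)c(Br)c(OCc3ccccc3)c(Br)c2O[C@H](c2cc(OCc3ccccc3)c(OCc3ccccc3)c(OCc3ccccc3)c2)[C@@H]1O | intermediate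
18 | (2R,3R)-5,7-bis(benzyloxy)-6,8-dibromo-3-hydroxy-2-[3,4,5-tris(benzyloxy)phenyl]chroman-4-ylium triflate (C4 cation) | [CH+]1c2c(OCc3ccccc3)c(Br)c(OCc3ccccc3)c(Br)c2O[C@H](c2cc(OCc3ccccc3)c(OCc3ccccc3)c(OCc3ccccc3)c2)[C@@H]1O.[O-]S(=O)(=O)C(F)(F)F | intermediate
19 | (2R,3R)-5,7-bis(benzyloxy)-8-bromo-6-{(2R,3R,4S)-5,7-bis(benzyloxy)-6,8-dibromo-3-hydroxy-2-[3,4,5-tris(benzyloxy)phenyl]-3,4-dihydro-2H-chromen-4-yl}-2-[3,4,5-tris(benzyloxy)phenyl]-3,4-dihydro-2H-chromen-3-yl 3,4,5-tris(benzyloxy)benzoate | O=C(O[C@@H]1Cc2c(c(Br)c(OCc3ccccc3)c([C@H]3c4c(OCc5ccccc5)c(Br)c(OCc5ccccc5)c(Br)c4O[C@H](c4cc(OCc5ccccc5)c(OCc5ccccc5)c(OCc5ccccc5)c4)[C@@H]3O)c2OCc2ccccc2)O[C@@H]1c1cc(OCc2ccccc2)c(OCc2ccccc2)c(OCc2ccccc2)c1)c1cc(OCc2ccccc2)c(OCc2ccccc2)c(OCc2ccccc2)c1 | intermediate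
20 | CNP0204196.2, (−)-epigallocatechin-(4β→6)-(−)-epigallocatechin 3-O-gallate | O=C(O[C@@H]1Cc2c(cc(O)c([C@H]3c4c(O)cc(O)cc4O[C@H](c4cc(O)c(O)c(O)c4)[C@@H]3O)c2O)O[C@@H]1c1cc(O)c(O)c(O)c1)c1cc(O)c(O)c(O)c1 | target

Total step count: 14. Longest linear sequence: 11 steps (steps 1, 2, 3, 5, 6, 7, 8, 9, 10, 13, 14).

Steps most likely to fail

1. Step 7. The tertiary benzylic cation at C3 may lose the C2 proton, which aromatises the furan ring and destroys the stereocentre, or the iodine(III) reagent may oxidise the electron-rich rings before the aryl shift. The fallback sets out from 9 and returns at 11 without a cation at C3 and without an oxidant for the arenes. Catalytic OsO4 with NMO in acetone–water should dihydroxylate the exocyclic alkene to the diol (2R)-4,6-bis(benzyloxy)-3-(hydroxymethyl)-2-[3,4,5-tris(benzyloxy)phenyl]-2,3-dihydro-1-benzofuran-3-ol F1 (both C3 epimers serve). Tosyl chloride in pyridine at 0 °C should sulfonylate only the primary hydroxyl to give the monotosylate F2. On warming, the electron-rich aryl carbon displaces tosylate from the CH2 group while the tertiary hydroxyl becomes the ketone (Tiffeneau-type semipinacol ring enlargement), giving 11.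

2. Step 13. Ionisation of the dibrominated electrophile may be slow, and the released alcohol may recapture the cation faster than the hindered C6 position attacks, so that elimination or decomposition takes over. The fallback sets out from 17 and returns at 19 by making the ionisation irreversible. Exchange of the 2-ethoxyethoxy group for benzylthio (BnSH, cat. BF3·OEt2, CH2Cl2, −20 °C) should give the 4β-benzylsulfanyl compound (2R,3S,4S)-5,7-bis(benzyloxy)-4-(benzylsulfanyl)-6,8-dibromo-2-[3,4,5-tris(benzyloxy)phenyl]-3,4-dihydro-2H-chromen-3-ol F3. Thiophilic activation with AgBF4 in THF at 0 °C in the presence of 15 precipitates silver thiolate, so the cation cannot revert and should be taken up by C6 of 15 to give 19.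

3. Step 6. Re-addition of Pd–H may move the double bond into the ring (aromatic 3-methylbenzofuran, loss of the C2 stereocentre), or Pd(0) may ionise the allylic aryl ether and erode the ee. The fallback sets out from 8 and returns at 9 without palladium. A tin-radical chain (hexabutylditin, diphenyl diselenide, sunlamp, benzene) should generate the aryl radical, which closes 5-exo-trig and is trapped as the primary selenide (2S)-4,6-bis(benzyloxy)-3-[(phenylselanyl)methyl]-2-[3,4,5-tris(benzyloxy)phenyl]-2,3-dihydro-1-benzofuran F4 (C3 epimers; the arrangement in space at C2 is that of 9, only the descriptor changes). Oxidation with H2O2 and pyridine at 0 °C gives the selenoxide F5, whose syn-elimination can only use the C3 hydrogen and should therefore give the exocyclic alkene 9.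

Further compounds
F1 | step 7 | (2R)-4,6-bis(benzyloxy)-3-(hydroxymethyl)-2-[3,4,5-tris(benzyloxy)phenyl]-2,3-dihydro-1-benzofuran-3-ol | OCC1(O)c2c(OCc3ccccc3)cc(OCc3ccccc3)cc2O[C@@H]1c1cc(OCc2ccccc2)c(OCc2ccccc2)c(OCc2ccccc2)c1
F2 | step 7 | [(2R)-4,6-bis(benzyloxy)-3-hydroxy-2-[3,4,5-tris(benzyloxy)phenyl]-2,3-dihydro-1-benzofuran-3-yl]methyl 4-methylbenzenesulfonate | Cc1ccc(cc1)S(=O)(=O)OCC1(O)c2c(OCc3ccccc3)cc(OCc3ccccc3)cc2O[C@@H]1c1cc(OCc2ccccc2)c(OCc2ccccc2)c(OCc2ccccc2)c1
F3 | step 13 | (2R,3S,4S)-5,7-bis(benzyloxy)-4-(benzylsulfanyl)-6,8-dibromo-2-[3,4,5-tris(benzyloxy)phenyl]-3,4-dihydro-2H-chromen-3-ol | c1ccccc1CS[C@H]1c2c(OCc3ccccc3)c(Br)c(OCc3ccccc3)c(Br)c2O[C@H](c2cc(OCc3ccccc3)c(OCc3ccccc3)c(OCc3ccccc3)c2)[C@@H]1O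
F4 | step 6 | (2S)-4,6-bis(benzyloxy)-3-[(phenylselanyl)methyl]-2-[3,4,5-tris(benzyloxy)phenyl]-2,3-dihydro-1-benzofuran | c1ccccc1[Se]CC1c2c(OCc3ccccc3)cc(OCc3ccccc3)cc2O[C@@H]1c1cc(OCc2ccccc2)c(OCc2ccccc2)c(OCc2ccccc2)c1
F5 | step 6 | (2S)-4,6-bis(benzyloxy)-3-[(phenylseleninyl)methyl]-2-[3,4,5-tris(benzyloxy)phenyl]-2,3-dihydro-1-benzofuran | O=[Se](c1ccccc1)CC1c2c(OCc3ccccc3)cc(OCc3ccccc3)cc2O[C@@H]1c1cc(OCc2ccccc2)c(OCc2ccccc2)c(OCc2ccccc2)c1
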